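**Remark (stereochemistry):** the target has no stereocentre and no configurationally stable axis (C5–H on ring A leaves the C–O–C unit free to rotate). It is a single achiral compound, so no enantioselective step is needed.

**Remark (starting material):** racemic 2,3-epoxycyclohexan-1-one is assumed to be a catalogue compound.

**Atom labels:** ring A is C1–C6 (C1–OH, C2–Br, C4–Br, C6–O), ring B is C1′–C6′ (C1′–O, C2′–OH, C3′–Br, C5′–Br, C6′–Br). The same labels are kept for intermediates in which ring A is not yet aromatic (C1 = carbonyl carbon, C6 = carbon bearing the ether oxygen).

## Structural features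

The target is a diaryl ether: ring A and ring B are joined only through the oxygen between C6 and C1′, and each ring carries a free OH (C1, C2′) ortho to that oxygen. It has no stereocentre and is achiral. Four of the five bromines (C2, C4, C3′, C5′) sit ortho or para to a free OH, where phenol-directed bromination puts them; the fifth, at C6′, is meta to C2′–OH and ortho to the ether oxygen and cannot be placed that way. The ether carbon C1′ is flanked by C2′–O and C6′–Br and C6 by C1–O, so the C6–O–C1′ linkage is hindered, electron-rich on both sides, and next to an aryl C–Br bond that competes in any metal-mediated arylation. Fragile points are the easily oxidised bis-phenol, possible closure of a dibenzo-p-dioxin by attack of C1–OH on C6′–Br under base or copper, and the C–Br bonds under reducing or metallating conditions. The real difficulty is therefore the hindered C6–O bond with C6′–Br already in place, not the ring bromination. The key step exploits that ring A is a 2-aryloxyphenol whose only other substituents are bromines ortho/para to C1–OH: C1 and C6 map onto the carbonyl and α-carbon of a cyclohexanone, so ring A can enter as 2,3-epoxycyclohexanone, with C6 as an sp3 electrophile, and be aromatised afterwards.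

## Logic of the disconnections

**10 ⇒ 9.** The bonds C2–Br, C4–Br, C3′–Br and C5′–Br are cut. These are exactly the positions ortho/para to the two free OH groups, whereas C6′–Br is kept because no directing effect would place it. The gain is that the unsymmetrical pentabromo pattern shrinks to one pre-set bromine. The forward step must be a four-fold bromination that stops cleanly and does not oxidise the bis-phenol.

**9 ⇒ 8.** The O–CH3 bond on the C2′ oxygen is cut (a functional group change only). C2′–OH has to stay masked while ring A is still a ketone, because a free ortho OH would add to the C1 carbonyl and lead toward a dibenzodioxin skeleton; the methyl group comes with 1. The forward step must cleave the methyl ether without touching the diaryl ether or the C–Br bond.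

**8 ⇒ 4.** Ring A is taken out of the aromatic oxidation level: the C2=C3 π bond is removed (hydrogens returned to C2 and C3) and C1–OH becomes C1=O. In 4 the ether carbon C6 is the α-carbon of an enone, which can be reached from an sp3 electrophile. The gain is that a hindered diaryl ether problem becomes an α-aryloxy enone problem. The forward step must dehydrogenate across C2–C3 (the only sp3 α-position) under conditions that spare Ar–Br.

**4 ⇒ 1 + 2 (key).** The O–C6 bond, the ether bond of the target, is cut, and water is formally returned across C5=C6 (through 3). Cutting here lets the ether oxygen stay on ring B as the phenol oxygen of 1, which already holds C6′–Br and the masked C2′–OH, while 2 supplies all six carbons of ring A and the C1 oxygen. The gain is full convergence to two one-ring catalogue compounds. In one sentence: the ether bond is made by opening 2 at C6 with the phenol oxygen of 1 before ring A is aromatic, which does not describe an aryl halide–phenol coupling. The forward step must open the epoxide at the α-carbon, alkylate at oxygen, and dehydrate.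

## Other disconnections considered

**Alternative 1:** (the first that comes to mind) Cut C6–O at the aromatic level. The forward key step is a copper-catalysed Ullmann coupling of 1 with 2-iodoanisole to give 1-bromo-3-methoxy-2-(2-methoxyphenoxy)benzene A1; double demethylation would give 9 and bromination 10. On paper this is one step shorter. However, the oxygen of 1 is flanked by Br and OMe and the partner is an electron-rich ortho-substituted aryl iodide, the slowest class for this coupling. More seriously, 1 and A1 carry their own C–Br bond ortho to oxygen, which under copper at high temperature is a competing electrophile (self-condensation, reduction). The SNAr variants avoid the metal but need several extra steps to turn the activating group into OH. The chosen plan makes the same bond at an sp3 carbon without metal, so the chemoselectivity question does not arise.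

**Alternative 2:** Cut C6–O oxidatively, as in the presumed biosynthesis. The forward key step is an anodic cross-coupling of 2,4,6-tribromophenol with 3,5,6-tribromo-2-methoxyphenol A2, through the bromodienone 2,4,6-tribromo-6-(2,3,5-tribromo-6-methoxyphenoxy)cyclohexa-2,4-dien-1-one A3. Zinc reduction would give 2,4-dibromo-6-(2,3,5-tribromo-6-methoxyphenoxy)phenol A4, and demethylation 10. The idea is attractive because ring A is exactly the ipso-substitution pattern of a tribromophenol. The grounds against it are mechanistic: both partners are oxidisable phenols of similar potential, so self-coupling of either competes with the cross-coupling. The oxidised tribromophenol can also be attacked at its para ipso carbon as well as at the ortho one. In addition, A2 has its third bromine meta to the phenol OH and would itself need a multistep preparation, so the route is longer and less selective.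

**Alternative 3:** Use the hidden symmetry of the core. The forward key step is reductive cleavage of one C–O bond of dibenzo-p-dioxin with lithium, then borylation and oxidation of the aryl anion to give 2,2′-oxydiphenol A5. Bromination would pass through 2,2′-oxybis(4,6-dibromophenol) A6 on the way to 10. The first four bromines would enter as desired, but the fifth must go onto one ring only, meta to OH and ortho to the ether oxygen. In A6 the two rings are identical and deactivated, and the position para to the ether oxygen competes, so the odd bromine cannot be placed with control. The chosen plan brings C6′–Br in with 1.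

Key step: step 1

## Steps

**Step 1**
Reactants: 1 2-bromo-6-methoxyphenol; 2 racemic 2,3-epoxycyclohexan-1-one (7-oxabicyclo[4.1.0]heptan-2-one)
Product: 4 2-(2-bromo-6-methoxyphenoxy)cyclohex-2-en-1-one, via trans-β-hydroxy ketone 3 (not isolated)
Conditions: 1 (1.0 equiv), 2 (1.2 equiv), Cs2CO3 (20 mol%), DMF, 80 °C; then TsOH·H2O (cat.), PhMe, reflux (Dean–Stark)
Reagents that add atoms: none
Why: This is a base-catalysed opening of an α,β-epoxy ketone by a heteroatom nucleophile followed by E1cB dehydration, the known way from epoxy ketones to 2-thio-, 2-amino-, 2-alkoxy- and 2-aryloxy-enones. The caesium phenoxide of 1 should attack the epoxide carbon α to the carbonyl (C6) in an SN2 sense with inversion to give the trans-hydroxy ketone 3, whose alkoxide is protonated by further 1, so the phenoxide is regenerated and catalytic base suffices. Loss of water from 3 (C6–H is acidified by the carbonyl and the aryloxy group, hydroxide leaves from C5) should give 4, the thermodynamic sink as a conjugated, oxygen-stabilised enone, and the acid/Dean–Stark stage completes this dehydration. The selectivity needed is α- over β-opening and O- over C-alkylation: C6 is activated toward SN2 by the adjacent C=O as in an α-halo ketone while C5 is an ordinary secondary epoxide carbon, and a caesium phenoxide in DMF reacts at oxygen. No metal is present, so the C6′–Br bond of 1 is not a competing electrophile, and the small sp3 electrophile should be reached by the phenoxide oxygen despite its two ortho substituents. No ring is closed, and the stereocentres of 2 and 3 are transient and erased when C5=C6 forms, so racemic 2 suffices. The product already holds the complete C12O3 skeleton of 10, with the C1 carbonyl as the latent C1–OH.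

**Step 2**
Reactants: 4 2-(2-bromo-6-methoxyphenoxy)cyclohex-2-en-1-one
Product: 8 2-(2-bromo-6-methoxyphenoxy)phenol, via α′-phenylselanyl enone 5 (not isolated), via selenoxide 6 (not isolated), via cross-conjugated dienone 7 (not isolated)
Conditions: LiHMDS (1.1 equiv), THF, −78 °C; PhSeCl (1.1 equiv), −78 °C; then 30% aq. H2O2 (3 equiv), pyridine, CH2Cl2, 0 °C → rt
Reagents that add atoms: none
Why: Kinetic deprotonation of the enone at its only sp3 α-carbon (C2) should give the cross-conjugated lithium enolate, which is selenenylated to 5; oxidation to 6 and selenoxide syn-elimination toward the C3 hydrogens should give dienone 7, the keto tautomer of 8, which enolises at once (α-selenenylation/selenoxide elimination used as an enone-to-phenol dehydrogenation). The amide base at −78 °C and H2O2/pyridine at 0 °C should leave the aryl C–Br bond and both ether bonds untouched, and no halogenating agent or transition metal is present that could attack ring B.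

**Step 3**
Reactants: 8 2-(2-bromo-6-methoxyphenoxy)phenol
Product: 9 3-bromo-2-(2-hydroxyphenoxy)phenol
Conditions: BBr3 (3 equiv), CH2Cl2, −78 → 0 °C; then H2O
Reagents that add atoms: none
Why: Lewis-acid demethylation of an aryl methyl ether: boron binds the methoxy oxygen and bromide attacks the methyl carbon (SN2). The diaryl ether should survive because both of its carbons are sp2, and aryl bromides are inert to BBr3.

**Step 4**
Reactants: 9 3-bromo-2-(2-hydroxyphenoxy)phenol
Product: 10 3,4,6-tribromo-2-(3,5-dibromo-2-hydroxyphenoxy)phenol (target)
Conditions: Br2 (4.0 equiv), AcOH, 10 °C → rt
Reagents that add atoms: bromine, BrBr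
Why: Phenol-directed electrophilic aromatic bromination: C2, C4, C3′ and C5′ are the four positions ortho/para to the two free OH groups and the only strongly activated C–H positions, so four equivalents should give 10. The remaining C–H positions (C3, C5, C4′) are meta to OH and end up flanked by bromine, which should stop the reaction at the pentabromide.

## Compound list

1 | 2-bromo-6-methoxyphenol | COc1cccc(Br)c1O | starting material
2 | 2,3-epoxycyclohexan-1-one (7-oxabicyclo[4.1.0]heptan-2-one), cis-fused, racemic, one enantiomer drawn | O=C1CCC[C@H]2O[C@@H]12 | starting material
3 | trans-2-(2-bromo-6-methoxyphenoxy)-3-hydroxycyclohexan-1-one, racemic, one enantiomer drawn, not isolated | O=C1CCC[C@@H](O)[C@@H]1Oc1c(Br)cccc1OC | intermediate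
4 | 2-(2-bromo-6-methoxyphenoxy)cyclohex-2-en-1-one | COc1cccc(Br)c1OC1=CCCCC1=O | intermediate
5 | 2-(2-bromo-6-methoxyphenoxy)-6-(phenylselanyl)cyclohex-2-en-1-one, racemic, not isolated | COc1cccc(Br)c1OC1=CCCC([Se]c2ccccc2)C1=O | intermediate
6 | 2-(2-bromo-6-methoxyphenoxy)-6-(phenylseleninyl)cyclohex-2-en-1-one, mixture of diastereomers, not isolated | COc1cccc(Br)c1OC1=CCCC([Se](=O)c2ccccc2)C1=O | intermediate
7 | 2-(2-bromo-6-methoxyphenoxy)cyclohexa-2,5-dien-1-one, not isolated | COc1cccc(Br)c1OC1=CCC=CC1=O | intermediate
8 | 2-(2-bromo-6-methoxyphenoxy)phenol | COc1cccc(Br)c1Oc1ccccc1O | intermediate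
9 | 3-bromo-2-(2-hydroxyphenoxy)phenol | Oc1ccccc1Oc1c(O)cccc1Br | intermediate
10 | 3,4,6-tribromo-2-(3,5-dibromo-2-hydroxyphenoxy)phenol (achiral) | Oc1c(Br)cc(Br)cc1Oc1c(O)c(Br)cc(Br)c1Br | target

## Step count and least certain steps

Total step count: 4. Longest linear sequence: 4 steps (1 or 2 to 10).

**Step 1 (key step).** The phenoxide of 1, hindered by two ortho substituents, may open the epoxide too slowly. Base-induced isomerisation of 2, opening at the β-carbon, or incomplete dehydration of 3 could then take over. The fallback sets out from 1 and comes back at 4. Alkylation of 1 with commercial 2-chlorocyclohexanone (K2CO3, cat. KI, DMF, 60 °C) should give 2-(2-bromo-6-methoxyphenoxy)cyclohexan-1-one F1. Silylation under equilibrating conditions (TMSCl, NaI, Et3N, MeCN) should enolise toward the aryloxy-bearing carbon and give {[2-(2-bromo-6-methoxyphenoxy)cyclohex-1-en-1-yl]oxy}trimethylsilane F2. Saegusa–Ito oxidation (Pd(OAc)2, MeCN, rt) should then give 4.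

**Step 2.** Selenenylation may not stay at C2 (γ-deprotonation, double selenenylation), the elimination may be incomplete, or electrophilic selenium by-products may attack the newly formed electron-rich phenol. The fallback sets out from 1, comes back at 8, and gives up the cyclohexenone surrogate. SNAr of 1 on 2-fluorobenzaldehyde (K2CO3, DMF, 120 °C; the ortho formyl group activates, no metal) should give 2-(2-bromo-6-methoxyphenoxy)benzaldehyde F3. Baeyer–Villiger oxidation with mCPBA (CH2Cl2, rt; aryl migration favoured by the ortho aryloxy donor) should give 2-(2-bromo-6-methoxyphenoxy)phenyl formate F4. Methanolysis (cat. K2CO3, MeOH) should give 8.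

**Step 4.** The four-fold bromination may over-run at positions activated by the ether oxygen, may stop short and leave mixtures of tri- and tetrabromides, or bromine may oxidise the bis-phenol. The fallback sets out from 8, comes back at 10, and stages the halogenation with the ring-B oxygen still masked. Br2 (3 equiv, AcOH) on 8 should brominate ring A ortho/para to its OH and ring B para to the methoxy group (C5′) to give 2,4-dibromo-6-(2,3-dibromo-6-methoxyphenoxy)phenol F5. BBr3 should then give 3,4-dibromo-2-(3,5-dibromo-2-hydroxyphenoxy)phenol F6. Its only remaining activated position is C3′, which NBS (1 equiv, MeCN) should brominate to give 10.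

## Further compounds

F1 | step 1 | 2-(2-bromo-6-methoxyphenoxy)cyclohexan-1-one (racemic) | COc1cccc(Br)c1OC1CCCCC1=O
F2 | step 1 | {[2-(2-bromo-6-methoxyphenoxy)cyclohex-1-en-1-yl]oxy}trimethylsilane | COc1cccc(Br)c1OC1=C(O[Si](C)(C)C)CCCC1
F3 | step 2 | 2-(2-bromo-6-methoxyphenoxy)benzaldehyde | COc1cccc(Br)c1Oc1ccccc1C=O
F4 | step 2 | 2-(2-bromo-6-methoxyphenoxy)phenyl formate | COc1cccc(Br)c1Oc1ccccc1OC=O
F5 | step 4 | 2,4-dibromo-6-(2,3-dibromo-6-methoxyphenoxy)phenol | COc1ccc(Br)c(Br)c1Oc1cc(Br)cc(Br)c1O
F6 | step 4 | 3,4-dibromo-2-(3,5-dibromo-2-hydroxyphenoxy)phenol | Oc1ccc(Br)c(Br)c1Oc1cc(Br)cc(Br)c1O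
A1 | alternative 1 | 1-bromo-3-methoxy-2-(2-methoxyphenoxy)benzene | COc1ccccc1Oc1c(Br)cccc1OC
A2 | alternative 2 | 3,5,6-tribromo-2-methoxyphenol | COc1c(Br)cc(Br)c(Br)c1O
A3 | alternative 2 | 2,4,6-tribromo-6-(2,3,5-tribromo-6-methoxyphenoxy)cyclohexa-2,4-dien-1-one (racemic) | COc1c(Br)cc(Br)c(Br)c1OC1(Br)C=C(Br)C=C(Br)C1=O
A4 | alternative 2 | 2,4-dibromo-6-(2,3,5-tribromo-6-methoxyphenoxy)phenol | COc1c(Br)cc(Br)c(Br)c1Oc1cc(Br)cc(Br)c1O
A5 | alternative 3 | 2,2′-oxydiphenol | Oc1ccccc1Oc1ccccc1O
A6 | alternative 3 | 2,2′-oxybis(4,6-dibromophenol) | Oc1c(Br)cc(Br)cc1Oc1cc(Br)cc(Br)c1O
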